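I watch the coupling partner.

| flask | substrate | coupling partner | protic impurity | remark | time |
|---|---|---|---|---|---|
| north-west | 34 mM | 68 mM | 27 mM | run made earlier |  |
| east | 34 mM | 68 mM | 29 mM | run made earlier |  |
| north-east | 34 mM | 68 mM | 25 mM | run made earlier |  |
| north | 81 mM | 68 mM | 34 mM | run made earlier |  |
| spring | 34 mM | 68.0 mM | 34.0 mM |  | 2.0 min |
| summer | 150 mM | 68.0 mM | 25.0 mM |  | 3.0 min |

- north-west (time / s: target / %): 10.0: 44.9; 20.0: 66.3; 40.0: 85.2; 60.0: 92.0; 80.0: 94.8
- east (time / s: target / %): 10.0: 44.5; 12.0: 50.1; 25.0: 73.1; 40.0: 84.5; 80.0: 94.4
- north-east (time / s: target / %): 10.0: 44.8; 20.0: 66.4; 40.0: 84.9; 60.0: 92.7; 80.0: 95.3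
- north (time / s: target / %): 15.0: 48.3; 30.0: 59.0; 50.0: 62.8; 60.0: 62.9; 80.0: 63.2

(each reading ± 0.3 percentage points)

- the earlier runs were read with a standard deviation of 0.3 percentage points
- reactions considered so far: substrate <-> intermediate + leaving ligand; coupling partner + intermediate -> target; 2 coupling partner -> self-condensation product; coupling partner + protic impurity -> quenched reagent

1. the winner by amount of target, in percent of the substrate charged; "neither" if no more than 2 percentage points parts them (spring / summer / neither)
2. how much target is there at the end, in percent of the substrate charged: spring
3. how much target is there at the end, in percent of the substrate charged: summer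

With the main step by itself, substrate giving intermediate and intermediate taking one coupling partner to give target, the spring flask has room for 100 % of its substrate, while the summer flask, with 150 mM of substrate against 68.0 mM of partner, stops at 45.3 %, so there the partner is the limiting reagent.

Next I add the quench by protic impurity, which charges a toll on the partner. The north run, also short of partner, reads 62.8 % at 50.0 s and 63.2 % at 80.0 s; that flat end is 51.2 mM of target from 68 mM of partner, so 16.8 mM went elsewhere, or 0.328 partner lost per target made. The quench goes with partner times impurity and the target follows the substrate, so I assume this toll scales as partner charge times impurity charge over substrate charge, and I call the toll divided by that group the toll coefficient 0.0115 mM⁻¹.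

For the summer flask the toll comes to 0.130, so I reckon 60.2 mM of target, or 40.1 %. For the spring flask it comes to 0.782, so I reckon that its substrate needs 60.6 mM of partner, which would leave 7.41 mM spare, and time is what remains to reckon.

The last two steps get no separate sum of mine: I count self-condensation inside the north run's loss, and I take the way back from intermediate together with the slow tail of the readings. In the north-west run the last two readings give that tail a half-life of 32.2 s, which carried to 2.0 min at that run's 27 mM of impurity gives me 97.8 %, my rough figure for spring.

The forecast gives spring, with 96 % and 39 %, a little under my spring figure: "Spring clearly wins on percent of substrate charged".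

The winner is spring, which gives 96.9 % of target, and the summer flask gives 40.0 % and ends with 0 % of its coupling partner left.

    substrate ⇌ intermediate + leaving ligand (K = 0.00150 M, k = 0.0680 s⁻¹)
    coupling partner + intermediate → target (k = 75.0 M⁻¹ s⁻¹)
    2 coupling partner → self-condensation product (k = 0.0160 M⁻¹ s⁻¹)
    coupling partner + protic impurity → quenched reagent (k = 0.890 M⁻¹ s⁻¹)

By the toll coefficient I had 7.84 mM of partner lost in the summer flask, and that flask holds 7.59 mM of quenched reagent and 0.228 mM of self-condensation product, which at two partner apiece makes 8.05 mM of partner. A neighbour of spring charged with 17 mM of partner has a toll of 0.196 by the same coefficient, so I reckon 41.8 % of target for it, and that neighbour flask gives 40.0 %.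

Readings and results stem from a simulated flask on assumed constants; noise was put on by code.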